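**Retrosynthetic overview**
1. The target comes from a 1β-flavenyl-3α,4α-epoxy-eudesm-11-en-2-one. The C2 ketone is only a temporary handle: SmI2 opens the oxirane to the C4 carbinol, then C2 is reduced and deoxygenated by a radical route.
2. Key C1–C4′ bond: Mukaiyama–Michael addition of the C1 enol silane of 3α,4α-epoxy-eudesm-11-en-2-one to 5,7,8-trimethoxyflavylium triflate, the ring-closed, O-activated form of the 2-hydroxychalcone.
3. The epoxy ketone comes from eudesma-3,11-dien-2-one, made by 1,2-carbonyl transposition (α-hydroxylation, diosphenol triflate, Pd/formate) of trans-dihydro-α-cyperone. (+)-α-Cyperone comes from (+)-dihydrocarvone and ethyl vinyl ketone by an imine-directed Michael addition and aldol closure.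
4. The flavylium salt comes from 2-hydroxy-3,4,6-trimethoxybenzaldehyde and acetophenone; the aldehyde from 3,4,5-trimethoxyphenol.
5. Ring order: ring B from the chiral pool, then ring A by annulation; the benzo ring is given and the pyrylium ring is closed before the union; no ring is formed after the coupling.

Assumption and convention: commercial (+)-dihydrocarvone (C2-epimer mixture, C5 = R) is used as such because C2 is planarised in step 5. The decalin carries eudesmane numbering (C10 = methyl-bearing quaternary ring-fusion carbon, C5 = ring-fusion CH, C4 = carbinol carbon, C7 = isopropenyl-bearing carbon; β = face of the C10 methyl); the chromene carries primed numbers.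

**Route**

Step 1
Reactants: 1 3,4,5-trimethoxyphenol
Product: 2 1,2,3,5-tetramethoxybenzene
Conditions: MeI (1.5 equiv), K2CO3 (2 equiv), acetone, reflux
Reagents that add atoms: iodomethane (CI)
Why: Williamson O-methylation of the phenoxide; no stereocentre is involved.

Step 2
Reactants: 2 1,2,3,5-tetramethoxybenzene
Product: 4 2,3,4,6-tetramethoxybenzaldehyde, via aryl iminium chloride 3 (not isolated)
Conditions: POCl3 (1.2 equiv), DMF, 0 → 70 °C; then ice-water, aq NaOAc
Reagents that add atoms: N,N-dimethylformamide (CN(C)C=O); water (O)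
Why: Vilsmeier–Haack formylation; the two free ring positions are equivalent by symmetry and strongly activated, so a single aldehyde forms.

Step 3
Reactants: 4 2,3,4,6-tetramethoxybenzaldehyde
Product: 5 2-hydroxy-3,4,6-trimethoxybenzaldehyde
Conditions: BCl3 (1.1 equiv), CH2Cl2, −78 → 0 °C; then H2O
Reagents that add atoms: none
Why: Chelation-directed ortho-demethylation by BCl3; the 2-methoxy group, buttressed between the formyl and the 3-methoxy group and twisted out of conjugation, is the more basic ortho ether and is cleaved selectively.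

Step 4
Reactants: 5 2-hydroxy-3,4,6-trimethoxybenzaldehyde, 6 acetophenone
Product: 8 5,7,8-trimethoxyflavylium triflate, via 2-hydroxychalcone 7 (not isolated)
Conditions: CF3SO3H (3 equiv), AcOH, 20 °C, 24 h; precipitation with Et2O
Reagents that add atoms: trifluoromethanesulfonic acid (OS(=O)(=O)C(F)(F)F)
Why: Acid-mediated crossed aldol (Claisen–Schmidt) condensation followed by cyclodehydration of the 2-hydroxychalcone to the aromatic pyrylium salt, which precipitates and drives the equilibrium.

Step 5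
Reactants: 9 (+)-dihydrocarvone, 10 (R)-1-phenylethylamine
Product: 11 N-[(R)-1-phenylethyl] imine of dihydrocarvone
Conditions: toluene, p-TsOH (cat.), reflux, Dean–Stark
Reagents that add atoms: none
Why: Imine condensation with azeotropic water removal; C2 becomes labile through imine–enamine tautomerism while C5 (R) is untouched.

Step 6
Reactants: 11 N-[(R)-1-phenylethyl] imine of dihydrocarvone, 12 ethyl vinyl ketone
Product: 14 (2S,5R)-2-methyl-2-(3-oxopentyl)-5-(prop-1-en-2-yl)cyclohexan-1-one, via Michael adduct imine 13 (not isolated)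
Conditions: THF, 40 °C, 4 d; then 10% aq AcOH, 20 °C
Reagents that add atoms: water (O)
Why: Auxiliary-controlled Michael addition of the more substituted secondary enamine tautomer (aza-ene-like chair transition state with internal N–H transfer); the (R)-phenylethyl group directs the enone to the face that gives the 10S quaternary centre (C10 methyl cis to the isopropenyl group), the matched pairing with 5R.

Step 7
Reactants: 14 (2S,5R)-2-methyl-2-(3-oxopentyl)-5-(prop-1-en-2-yl)cyclohexan-1-one
Product: 16 (+)-α-cyperone, via aldol ketol 15 (not isolated)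
Conditions: NaOMe (1 equiv), MeOH, 20 → 65 °C
Reagents that add atoms: none
Why: Intramolecular aldol condensation (second stage of a Robinson annulation) closes ring A through the only six-membered mode; C7 and C10 are not affected.

Step 8
Reactants: 16 (+)-α-cyperone
Product: 18 eudesm-11-en-3-one (4α-methyl, 5α-H), via lithium enolate 17 (not isolated)
Conditions: Li (2.5 equiv), NH3(l)/THF, t-BuOH (1.0 equiv), −78 °C; then solid NH4Cl
Reagents that add atoms: none
Why: Dissolving-metal (Birch-type) enone reduction; axial protonation of the C5 carbanion gives the trans-fused decalin (5α-H), the C4 methyl settles equatorial (4α) on ketonisation, and the isolated isopropenyl group is not reduced.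

Step 9
Reactants: 18 eudesm-11-en-3-one
Product: 20 2α-hydroxy-eudesm-11-en-3-one, via potassium enolate 19 (not isolated)
Conditions: KN(SiMe3)2 (1.1 equiv), THF, −78 °C; then 2-(phenylsulfonyl)-3-phenyloxaziridine (1.3 equiv), −78 °C; aq NH4Cl
Reagents that add atoms: 2-(phenylsulfonyl)-3-phenyloxaziridine (O=S(=O)(c1ccccc1)N1OC1c1ccccc1)
Why: Kinetic deprotonation at the C2 methylene (not the C4 methine) and Davis oxaziridine enolate hydroxylation from the α-face opposite the axial C10 methyl; the new C2 centre is erased in step 10.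

Step 10
Reactants: 20 2α-hydroxy-eudesm-11-en-3-one
Product: 22 3-hydroxy-eudesma-3,11-dien-2-one, via 2,3-diketone 21 (not isolated)
Conditions: Dess–Martin periodinane (1.3 equiv), CH2Cl2, 20 °C; then Et3N (cat.)
Reagents that add atoms: none
Why: Dess–Martin oxidation to the 1,2-diketone, which tautomerises to the more substituted, conjugated, hydrogen-bonded C3 enol (as 3-methylcyclohexane-1,2-dione does); the C4 centre is deliberately given up and C5 is not touched under these near-neutral conditions.

Step 11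
Reactants: 22 3-hydroxy-eudesma-3,11-dien-2-one
Product: 23 3-(trifluoromethylsulfonyloxy)eudesma-3,11-dien-2-one
Conditions: (CF3SO2)2O (1.2 equiv), pyridine (3 equiv), CH2Cl2, −78 → 0 °C
Reagents that add atoms: trifluoromethanesulfonic anhydride (O=S(=O)(OS(=O)(=O)C(F)(F)F)C(F)(F)F)
Why: O-Sulfonylation of the acidic diosphenol enol fixes the C3=C4 double bond as a vinyl triflate.

Step 12
Reactants: 23 3-(trifluoromethylsulfonyloxy)eudesma-3,11-dien-2-one
Product: 24 eudesma-3,11-dien-2-one
Conditions: Pd(OAc)2 (5 mol %), PPh3 (10 mol %), HCO2H (2 equiv), Bu3N (3 equiv), DMF, 60 °C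
Reagents that add atoms: none
Why: Palladium-catalysed formate hydrogenolysis of the vinyl triflate (oxidative addition, formate decarboxylation, reductive elimination) replaces OTf by H and leaves the enone and the isopropenyl group alone.

Step 13
Reactants: 24 eudesma-3,11-dien-2-one
Product: 25 3α,4α-epoxy-eudesm-11-en-2-one
Conditions: H2O2 (30% aq, 3 equiv), NaOH (0.3 equiv), MeOH, 0 → 20 °C
Reagents that add atoms: hydrogen peroxide (OO)
Why: Weitz–Scheffer nucleophilic epoxidation; hydroperoxide adds to C4 from the α-face, away from the syn-axial C10 methyl, and closes on C3, setting C3 and C4 (oxygen α, C4 methyl β), while the electron-rich isopropenyl group is inert to the nucleophilic oxidant.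

Step 14
Reactants: 25 3α,4α-epoxy-eudesm-11-en-2-one
Product: 27 2-(trimethylsilyloxy)-3α,4α-epoxy-eudesma-1,11-diene, via lithium enolate 26 (not isolated)
Conditions: LiN(iPr)2 (1.2 equiv), Me3SiCl (3 equiv), THF, −78 °C (internal quench); Et3N, pentane, filtration
Reagents that add atoms: chlorotrimethylsilane (C[Si](C)(C)Cl)
Why: Kinetic enolisation and O-silylation; C1 is the only enolisable position because C3 is an oxirane carbon, so a single regio-defined enol silane forms and the oxirane survives the low-temperature base.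

Step 15
Reactants: 27 2-(trimethylsilyloxy)-3α,4α-epoxy-eudesma-1,11-diene, 8 5,7,8-trimethoxyflavylium triflate (1.2 equiv)
Product: 28 1α-(5,7,8-trimethoxy-2-phenyl-4H-chromen-4-yl)-3α,4α-epoxy-eudesm-11-en-2-one
Conditions: CH2Cl2/MeCN 4:1, 2,6-lutidine (1.2 equiv), −78 → −30 °C; aq NaHCO3
Reagents that add atoms: none
Why: Mukaiyama–Michael addition of the enol silane to C4′ of the flavylium cation (the phenyl-blocked C2′ is not attacked); the electrophile enters on the α-face of C1, anti to the C10 methyl, through an open synclinal transition state with H-4′ tucked over ring A and the 5-methoxybenzo half turned away from C9/C10, which gives the C4′ configuration of the target.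

Step 16
Reactants: 28 1α-(5,7,8-trimethoxy-2-phenyl-4H-chromen-4-yl)-3α,4α-epoxy-eudesm-11-en-2-one
Product: 29 1β-(5,7,8-trimethoxy-2-phenyl-4H-chromen-4-yl)-3α,4α-epoxy-eudesm-11-en-2-one
Conditions: DBU (1 equiv), toluene, 50 °C
Reagents that add atoms: none
Why: Base-mediated epimerisation through the C1 enolate moves the bulky flavenyl group from the axial 1α to the equatorial 1β position (thermodynamic control); C4′ and the oxirane are untouched.

Step 17
Reactants: 29 1β-(5,7,8-trimethoxy-2-phenyl-4H-chromen-4-yl)-3α,4α-epoxy-eudesm-11-en-2-one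
Product: 30 4α-hydroxy-1β-(5,7,8-trimethoxy-2-phenyl-4H-chromen-4-yl)eudesm-11-en-2-one
Conditions: SmI2 (2.5 equiv, 0.1 M in THF), THF/MeOH 2:1, −90 °C, 10 min; pH 7 buffer
Reagents that add atoms: none
Why: Samarium diiodide reduction of an α,β-epoxy ketone; the ketyl cleaves the adjacent C3–O bond and the samarium enolate is protonated, so the C4–O bond is never broken and the 4α-hydroxy-4β-methyl centre is delivered with retention.

Step 18
Reactants: 30 4α-hydroxy-1β-(5,7,8-trimethoxy-2-phenyl-4H-chromen-4-yl)eudesm-11-en-2-one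
Product: 31 1β-(5,7,8-trimethoxy-2-phenyl-4H-chromen-4-yl)eudesm-11-ene-2β,4α-diol
Conditions: NaBH4 (2 equiv), MeOH/THF, 0 °C
Reagents that add atoms: none
Why: Borohydride carbonyl reduction; hydride enters from the α-face because the β-face carries two syn-axial methyls, giving mainly the 2β-alcohol, whose configuration is irrelevant because C2 is deoxygenated next.

Step 19
Reactants: 31 1β-(5,7,8-trimethoxy-2-phenyl-4H-chromen-4-yl)eudesm-11-ene-2β,4α-diol
Product: 33 O-(C2) S-methyl xanthate of the diol, via sodium xanthate 32 (not isolated)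
Conditions: NaH (1.05 equiv), imidazole (cat.), THF, 0 → 20 °C; CS2 (5 equiv); then MeI (3 equiv)
Reagents that add atoms: carbon disulfide (S=C=S); iodomethane (CI)
Why: Xanthate formation (first half of a Barton–McCombie deoxygenation); with one equivalent of base the more acidic secondary alkoxide forms and adds to the small electrophile CS2 in preference to the tertiary C4 hydroxyl, and S-methylation fixes the xanthate.

Step 20
Reactants: 33 O-(C2) S-methyl xanthate of the diol
Product: 34 CNP0390914.2
Conditions: Bu3SnH (3 equiv, 0.3 M), AIBN (0.2 equiv), toluene, 100 °C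
Reagents that add atoms: none
Why: Barton–McCombie radical deoxygenation; the C2 radical is quenched by the concentrated tin hydride before any β-scission because the equatorial C1–C4′ bond is orthogonal to the radical orbital, and no stereocentre, alkene or enol ether is touched.

**Compound list**
1 | 3,4,5-trimethoxyphenol | COc1cc(O)cc(OC)c1OC | starting material
2 | 1,2,3,5-tetramethoxybenzene | COc1cc(OC)c(OC)c(OC)c1 | intermediate
3 | N,N-dimethyl(2,3,4,6-tetramethoxybenzylidene)iminium chloride | C[N+](C)=Cc1c(OC)cc(OC)c(OC)c1OC.[Cl-] | intermediate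
4 | 2,3,4,6-tetramethoxybenzaldehyde | O=Cc1c(OC)cc(OC)c(OC)c1OC | intermediate
5 | 2-hydroxy-3,4,6-trimethoxybenzaldehyde | O=Cc1c(OC)cc(OC)c(OC)c1O | intermediate
6 | acetophenone | CC(=O)c1ccccc1 | starting material
7 | (E)-3-(2-hydroxy-3,4,6-trimethoxyphenyl)-1-phenylprop-2-en-1-one | O=C(/C=C/c1c(OC)cc(OC)c(OC)c1O)c1ccccc1 | intermediate
8 | 5,7,8-trimethoxy-2-phenylchromenylium (5,7,8-trimethoxyflavylium) trifluoromethanesulfonate | COc1cc(OC)c2ccc(-c3ccccc3)[o+]c2c1OC.[O-]S(=O)(=O)C(F)(F)F | intermediate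
9 | (+)-dihydrocarvone, (2R,5R)-2-methyl-5-(prop-1-en-2-yl)cyclohexan-1-one | C=C(C)[C@@H]1CC[C@@H](C)C(=O)C1 | starting material
10 | (R)-(+)-1-phenylethylamine | C[C@@H](N)c1ccccc1 | starting material
11 | N-[(R)-1-phenylethyl] imine of dihydrocarvone (5R; C2 epimers) | C=C(C)[C@@H]1CCC(C)C(=N[C@H](C)c2ccccc2)C1 | intermediate
12 | ethyl vinyl ketone (pent-1-en-3-one) | C=CC(=O)CC | starting material
13 | N-[(R)-1-phenylethyl] imine of (2S,5R)-2-methyl-2-(3-oxopentyl)-5-(prop-1-en-2-yl)cyclohexanone | C=C(C)[C@@H]1CC[C@@](C)(CCC(=O)CC)C(=N[C@H](C)c2ccccc2)C1 | intermediate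
14 | (2S,5R)-2-methyl-2-(3-oxopentyl)-5-(prop-1-en-2-yl)cyclohexan-1-one | C=C(C)[C@@H]1CC[C@@](C)(CCC(=O)CC)C(=O)C1 | intermediate
15 | 5-hydroxy-eudesm-11-en-3-one (aldol ketol; 7R,10S; C4 and C5 unassigned) | C=C(C)[C@@H]1CC[C@]2(C)C(O)(C1)C(C)C(=O)CC2 | intermediate
16 | (+)-α-cyperone, (7R,10S)-eudesma-4,11-dien-3-one | C=C(C)[C@@H]1CC[C@]2(C)C(C1)=C(C)C(=O)CC2 | intermediate
17 | lithium 3-enolate of eudesma-3,11-dien-3-ol (5α-H) | C=C(C)[C@@H]1CC[C@]2(C)[C@@H](C1)C(C)=C([O-])CC2.[Li+] | intermediate
18 | eudesm-11-en-3-one (4α-methyl, 5α-H, 7β-isopropenyl, 10β-methyl; trans-dihydro-α-cyperone) | C=C(C)[C@@H]1CC[C@]2(C)[C@@H](C1)[C@H](C)C(=O)CC2 | intermediate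
19 | potassium 2-en-3-olate of 18 | C=C(C)[C@@H]1CC[C@]2(C)[C@@H](C1)[C@H](C)C([O-])=CC2.[K+] | intermediate
20 | 2α-hydroxy-eudesm-11-en-3-one (4α-methyl, 5α-H) | C=C(C)[C@@H]1CC[C@]2(C)[C@@H](C1)[C@H](C)C(=O)[C@H](O)C2 | intermediate
21 | eudesm-11-ene-2,3-dione (4α-methyl, 5α-H) | C=C(C)[C@@H]1CC[C@]2(C)[C@@H](C1)[C@H](C)C(=O)C(=O)C2 | intermediate
22 | 3-hydroxy-eudesma-3,11-dien-2-one (5α-H) | C=C(C)[C@@H]1CC[C@]2(C)[C@@H](C1)C(C)=C(O)C(=O)C2 | intermediate
23 | 3-(trifluoromethylsulfonyloxy)eudesma-3,11-dien-2-one (5α-H) | C=C(C)[C@@H]1CC[C@]2(C)[C@@H](C1)C(C)=C(OS(=O)(=O)C(F)(F)F)C(=O)C2 | intermediate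
24 | eudesma-3,11-dien-2-one (5α-H, 7β-isopropenyl, 10β-methyl) | C=C(C)[C@@H]1CC[C@]2(C)[C@@H](C1)C(C)=CC(=O)C2 | intermediate
25 | 3α,4α-epoxy-eudesm-11-en-2-one (4β-methyl, 5α-H) | C=C(C)[C@@H]1CC[C@]2(C)[C@@H](C1)[C@]3(C)O[C@@H]3C(=O)C2 | intermediate
26 | lithium 1-en-2-olate of 25 | C=C(C)[C@@H]1CC[C@]2(C)[C@@H](C1)[C@]3(C)O[C@@H]3C([O-])=C2.[Li+] | intermediate
27 | 2-(trimethylsilyloxy)-3α,4α-epoxy-eudesma-1,11-diene | C=C(C)[C@@H]1CC[C@]2(C)[C@@H](C1)[C@]3(C)O[C@@H]3C(O[Si](C)(C)C)=C2 | intermediate
28 | 1α-(5,7,8-trimethoxy-2-phenyl-4H-chromen-4-yl)-3α,4α-epoxy-eudesm-11-en-2-one (C4′ arranged as in 34) | C=C(C)[C@@H]1CC[C@]2(C)[C@@H](C1)[C@]3(C)O[C@@H]3C(=O)[C@@H]2[C@@H]4C=C(c5ccccc5)Oc5c(OC)c(OC)cc(OC)c54 | intermediate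
29 | 1β-(5,7,8-trimethoxy-2-phenyl-4H-chromen-4-yl)-3α,4α-epoxy-eudesm-11-en-2-one (C4′ arranged as in 34) | C=C(C)[C@@H]1CC[C@]2(C)[C@@H](C1)[C@]3(C)O[C@@H]3C(=O)[C@H]2[C@@H]4C=C(c5ccccc5)Oc5c(OC)c(OC)cc(OC)c54 | intermediate
30 | 4α-hydroxy-1β-(5,7,8-trimethoxy-2-phenyl-4H-chromen-4-yl)eudesm-11-en-2-one | C=C(C)[C@@H]1CC[C@]2(C)[C@@H](C1)[C@](C)(O)CC(=O)[C@H]2[C@@H]3C=C(c4ccccc4)Oc4c(OC)c(OC)cc(OC)c43 | intermediate
31 | 1β-(5,7,8-trimethoxy-2-phenyl-4H-chromen-4-yl)eudesm-11-ene-2β,4α-diol (major C2 epimer) | C=C(C)[C@@H]1CC[C@]2(C)[C@@H](C1)[C@](C)(O)C[C@@H](O)[C@H]2[C@@H]3C=C(c4ccccc4)Oc4c(OC)c(OC)cc(OC)c43 | intermediate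
32 | sodium O-(C2) xanthate of 31 | C=C(C)[C@@H]1CC[C@]2(C)[C@@H](C1)[C@](C)(O)C[C@@H](OC(=S)[S-])[C@H]2[C@@H]3C=C(c4ccccc4)Oc4c(OC)c(OC)cc(OC)c43.[Na+] | intermediate
33 | O-(C2) S-methyl xanthate (dithiocarbonate) of 31 | C=C(C)[C@@H]1CC[C@]2(C)[C@@H](C1)[C@](C)(O)C[C@@H](OC(=S)SC)[C@H]2[C@@H]3C=C(c4ccccc4)Oc4c(OC)c(OC)cc(OC)c43 | intermediate
34 | CNP0390914.2, (1S,4R,5R,7R,10S)-1-[(4R)-5,7,8-trimethoxy-2-phenyl-4H-chromen-4-yl]eudesm-11-en-4-ol (1β-flavenyl, 4α-OH, 5α-H) | C=C(C)[C@@H]1CC[C@]2(C)[C@@H](C1)[C@](C)(O)CC[C@H]2[C@@H]1C=C(c2ccccc2)Oc2c(OC)c(OC)cc(OC)c21 | target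

**Totals**
Total step count: 20. Longest linear sequence: 16 steps (steps 5–20, from 9).

**Steps most likely to fail**

Step 15 is the largest risk. The sense of attack at C4′ rests on an open transition-state model and cannot be predicted with certainty, and the oxirane must survive the silyl triflate that is formed.

Step 19 is the second risk. The secondary C2 hydroxyl is axial and flanked by two syn-axial methyls, and the tertiary C4 hydroxyl can compete for xanthate formation. The fallback sets out from 30 and comes back at 34; it removes the carbonyl by a hydrazone reduction instead of the alcohol and radical route. Ketone 30 is condensed with p-toluenesulfonyl hydrazide (EtOH, 50 °C) to the tosylhydrazone of 30 F3. F3 is reduced with catecholborane (CHCl3, 0 °C) and then heated with NaOAc·3H2O, which expels sulfinate and dinitrogen and leaves the C2 methylene of 34.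

Step 11, with the oxidation-level shuffle of steps 9 and 10 that feeds it, is the third risk. It depends on the diosphenol sitting as the C3 enol and being triflated on that oxygen only. The fallback sets out from 16 and comes back at 24; it introduces the C2 carbonyl by allylic C–H oxidation instead of transposition. Compound 16 is reduced with Li/NH3 as in step 8, but enolate 17 is trapped with PhNTf2 to give 3-(trifluoromethylsulfonyloxy)eudesma-3,11-diene F1. Hydrogenolysis with Pd(OAc)2, PPh3, HCO2H and Bu3N in DMF gives eudesma-3,11-diene (α-selinene) F2. The C2 allylic methylene of F2 is oxidised with CrO3·3,5-dimethylpyrazole (CH2Cl2, −20 °C) to 24.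

**Further compounds**
F1 | step 11 | 3-(trifluoromethylsulfonyloxy)eudesma-3,11-diene (5α-H) | C=C(C)[C@@H]1CC[C@]2(C)[C@@H](C1)C(C)=C(OS(=O)(=O)C(F)(F)F)CC2
F2 | step 11 | eudesma-3,11-diene (α-selinene) | C=C(C)[C@@H]1CC[C@]2(C)[C@@H](C1)C(C)=CCC2
F3 | step 19 | p-toluenesulfonylhydrazone of 30 | C=C(C)[C@@H]1CC[C@]2(C)[C@@H](C1)[C@](C)(O)CC(=NNS(=O)(=O)c3ccc(C)cc3)[C@H]2[C@@H]3C=C(c4ccccc4)Oc4c(OC)c(OC)cc(OC)c43
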